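**Strategy.** The plan rests on cutting the C2–C3 bond of the dihydrobenzofuran ring. C2 is an ether carbon flanked by O1 and the catechol ring, so its C–H is hydridic; C3 carries the benzo ring and the ester, so it can be a donor/acceptor carbene. A chiral dirhodium carboxylate decomposes a methyl aryldiazoacetate whose ortho oxygen bears a 3,4-bis(benzyloxy)benzyl group. The carbene inserts into one enantiotopic O–CH2 hydrogen, closing the furan ring and fixing C2 in one operation. A C4 bromine on the precursor survives and later takes the danshensu acrylate by Heck coupling. C3 is then equilibrated to trans, and a single Lewis-acid debenzylation ends the route.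

Key step: step 10

Assumption 1: the sense of induction in step 10 is inferred from insertions of simpler 2-(benzyloxy)aryl diazoacetates, which points to the R-configured catalyst for a 2S product; if a test run shows the opposite sense, the mirror-image catalyst is used with nothing else changed.
Assumption 2: 3,4-bis(benzyloxy)benzyl chloride (8) and (R)-danshensu (17) are taken as catalogue compounds.

**Route**

Step 1
Reactants: 1 2-(benzyloxy)phenol
Product: 2 2-(benzyloxy)phenyl acetate
Conditions: Ac2O, pyridine, DMAP (cat.), CH2Cl2, 0 °C to rt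
Reagents that add atoms: acetic anhydride, CC(=O)OC(C)=O
Why: DMAP-catalysed O-acylation turns the phenol into the weaker director, so that the benzyloxy group steers the bromination that follows.

Step 2
Reactants: 2 2-(benzyloxy)phenyl acetate
Product: 3 2-(benzyloxy)-5-bromophenyl acetate
Conditions: NBS, MeCN, rt, dark
Reagents that add atoms: N-bromosuccinimide, O=C1CCC(=O)N1Br
Why: Electrophilic aromatic bromination should enter para to the ether oxygen, which outranks the acetoxy group as a director, while the unactivated benzyl phenyl ring stays untouched.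

Step 3
Reactants: 3 2-(benzyloxy)-5-bromophenyl acetate
Product: 5 2-(allyloxy)-1-(benzyloxy)-4-bromobenzene, via 2-(benzyloxy)-5-bromophenol 4 (not isolated)
Conditions: K2CO3, MeOH, rt; then allyl bromide, 50 °C
Reagents that add atoms: allyl bromide, C=CCBr
Why: Carbonate-mediated methanolysis of the aryl acetate frees the phenoxide, which undergoes Williamson O-allylation in the same flask.

Step 4
Reactants: 5 2-(allyloxy)-1-(benzyloxy)-4-bromobenzene
Product: 7 2-allyl-6-(benzyloxy)-3-bromophenol, via 6-allyl-2-(benzyloxy)-5-bromocyclohexa-2,4-dien-1-one 6 (not isolated)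
Conditions: N,N-diethylaniline, 190 °C, Ar
Reagents that add atoms: none
Why: The thermal aromatic Claisen rearrangement ([3,3]-sigmatropic shift) should deliver the allyl group to the only free ortho carbon, the one between the oxygen and the bromine, and the dienone then tautomerises to the phenol.

Step 5
Reactants: 7 2-allyl-6-(benzyloxy)-3-bromophenol; 8 3,4-bis(benzyloxy)benzyl chloride
Product: 9 3-allyl-1-(benzyloxy)-2-{[3,4-bis(benzyloxy)benzyl]oxy}-4-bromobenzene
Conditions: K2CO3, KI (cat.), DMF, 60 °C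
Reagents that add atoms: none
Why: Williamson etherification of the phenoxide with the electron-rich benzylic chloride (iodide catalysis) places the future C2 carbon on the oxygen that becomes O1.

Step 6
Reactants: 9 3-allyl-1-(benzyloxy)-2-{[3,4-bis(benzyloxy)benzyl]oxy}-4-bromobenzene
Product: 11 2-[3-(benzyloxy)-2-{[3,4-bis(benzyloxy)benzyl]oxy}-6-bromophenyl]acetaldehyde, via 3-[3-(benzyloxy)-2-{[3,4-bis(benzyloxy)benzyl]oxy}-6-bromophenyl]propane-1,2-diol 10 (not isolated)
Conditions: OsO4 (cat.), NaIO4, 2,6-lutidine, 1,4-dioxane–H2O (3:1), rt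
Reagents that add atoms: osmium tetroxide, O=[Os](=O)(=O)=O (turned over by sodium periodate, [Na+].[O-]I(=O)(=O)=O)
Why: Lemieux–Johnson oxidation (catalytic dihydroxylation, then periodate glycol cleavage) should cut the terminal alkene to the arylacetaldehyde without touching the benzyl ethers or the aryl bromide.

Step 7
Reactants: 11 2-[3-(benzyloxy)-2-{[3,4-bis(benzyloxy)benzyl]oxy}-6-bromophenyl]acetaldehyde
Product: 12 2-[3-(benzyloxy)-2-{[3,4-bis(benzyloxy)benzyl]oxy}-6-bromophenyl]acetic acid
Conditions: NaClO2, NaH2PO4, 2-methyl-2-butene, t-BuOH–THF–H2O, 0 °C to rt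
Reagents that add atoms: sodium chlorite, [Na+].[O-]Cl=O
Why: Pinnick oxidation converts the enolisable aldehyde to the acid under buffered conditions, the alkene scavenger removing hypochlorous acid before it can chlorinate the electron-rich rings.

Step 8
Reactants: 12 2-[3-(benzyloxy)-2-{[3,4-bis(benzyloxy)benzyl]oxy}-6-bromophenyl]acetic acid
Product: 13 methyl 2-[3-(benzyloxy)-2-{[3,4-bis(benzyloxy)benzyl]oxy}-6-bromophenyl]acetate
Conditions: MeI, K2CO3, DMF, rt
Reagents that add atoms: iodomethane, CI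
Why: SN2 O-alkylation of the carboxylate gives the methyl ester that the target keeps, and carbonate is too weak a base to cause C-methylation.

Step 9
Reactants: 13 methyl 2-[3-(benzyloxy)-2-{[3,4-bis(benzyloxy)benzyl]oxy}-6-bromophenyl]acetate
Product: 14 methyl 2-[3-(benzyloxy)-2-{[3,4-bis(benzyloxy)benzyl]oxy}-6-bromophenyl]-2-diazoacetate
Conditions: p-ABSA, DBU, MeCN, 0 °C to rt
Reagents that add atoms: 4-acetamidobenzenesulfonyl azide, CC(=O)Nc1ccc(cc1)S(=O)(=O)N=[N+]=[N-]
Why: Regitz diazo transfer, in which the DBU-derived arylacetate enolate attacks the sulfonyl azide and collapses to the aryldiazoacetate and the sulfonamide.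

Step 10
Reactants: 14 methyl 2-[3-(benzyloxy)-2-{[3,4-bis(benzyloxy)benzyl]oxy}-6-bromophenyl]-2-diazoacetate
Product: 15 methyl (2S,3R)-7-(benzyloxy)-2-[3,4-bis(benzyloxy)phenyl]-4-bromo-2,3-dihydro-1-benzofuran-3-carboxylate (cis)
Conditions: Rh2(R-PTTL)4 (2 mol %), 4 Å MS, toluene, −60 °C, slow addition of 14
Reagents that add atoms: none
Why: Loss of N2 at rhodium gives an electrophilic donor/acceptor carbene at C3, and the two ortho substituents hold the O–CH2 group over its empty orbital, so that a three-centre, hydride-transfer-like transition state forms the C2–C3 bond. The closest known reaction type is the enantioselective intramolecular C–H insertion of aryldiazoacetates into the benzylic C–H bonds of aryl benzyl ethers, which gives cis-2-aryl-2,3-dihydrobenzofuran-3-carboxylates. The ring O1–C2–C3–C3a–C7a closes by 1,5-insertion, the carbene carbon and the reacting carbon being linked through C3a, C7a and O1. C2 is set by the N-phthaloyl-tert-leucinate ligands, which pick one of the two enantiotopic hydrogens, while C3 arises cis to the aryl group under kinetic control and is corrected in step 11. The step needs chemoselectivity for this CH2 over the three plain benzyl ethers, the arenes and the aryl bromide; it is the only C–H that can reach the carbene through a five-membered ring, it is activated by O1 and a para-oxygenated ring, and slow addition at low temperature should suppress carbene dimerisation.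

Step 11
Reactants: 15 methyl (2S,3R)-7-(benzyloxy)-2-[3,4-bis(benzyloxy)phenyl]-4-bromo-2,3-dihydro-1-benzofuran-3-carboxylate
Product: 16 methyl (2S,3S)-7-(benzyloxy)-2-[3,4-bis(benzyloxy)phenyl]-4-bromo-2,3-dihydro-1-benzofuran-3-carboxylate (trans)
Conditions: NaOMe (0.3 equiv), MeOH–THF, 0 °C to rt; AcOH quench
Reagents that add atoms: none
Why: Base-mediated epimerisation by reversible deprotonation at C3, the only acidic stereocentre, should move the ester trans to the aryl group (thermodynamic control) with C2 untouched, and methoxide matches the methyl ester.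

Step 12
Reactants: 17 (R)-danshensu
Product: 18 benzyl (2R)-3-[3,4-bis(benzyloxy)phenyl]-2-hydroxypropanoate
Conditions: BnBr, K2CO3, DMF, rt, Ar
Reagents that add atoms: benzyl bromide, BrCc1ccccc1
Why: Williamson-type O-benzylation in which carbonate ionises only the acid and the two phenols, so that the secondary alcohol stays free and the stereocentre is not touched.

Step 13
Reactants: 18 benzyl (2R)-3-[3,4-bis(benzyloxy)phenyl]-2-hydroxypropanoate
Product: 19 benzyl (2R)-2-(acryloyloxy)-3-[3,4-bis(benzyloxy)phenyl]propanoate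
Conditions: acryloyl chloride, Et3N, CH2Cl2, −20 to 0 °C
Reagents that add atoms: acryloyl chloride, C=CC(Cl)=O
Why: Amine-mediated O-acylation of the secondary alcohol with the acid chloride at low temperature, which does not involve the C–H at the stereocentre.

Step 14
Reactants: 16 methyl (2S,3S)-7-(benzyloxy)-2-[3,4-bis(benzyloxy)phenyl]-4-bromo-2,3-dihydro-1-benzofuran-3-carboxylate; 19 benzyl (2R)-2-(acryloyloxy)-3-[3,4-bis(benzyloxy)phenyl]propanoate
Product: 20 methyl (2S,3S)-7-(benzyloxy)-4-[(E)-3-{[(2R)-1-(benzyloxy)-3-[3,4-bis(benzyloxy)phenyl]-1-oxopropan-2-yl]oxy}-3-oxoprop-1-en-1-yl]-2-[3,4-bis(benzyloxy)phenyl]-2,3-dihydro-1-benzofuran-3-carboxylate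
Conditions: Pd2(dba)3 (cat.), [(t-Bu)3PH]BF4 (cat.), Cy2NMe, 1,4-dioxane, 70 °C
Reagents that add atoms: none
Why: Mizoroki–Heck reaction in which the bulky electron-rich phosphine allows oxidative addition at the hindered C4–Br, syn insertion and β-hydride elimination give the E-cinnamate, and the hindered amine should leave C3 (already the stable epimer) and the lactate centre alone.

Step 15
Reactants: 20 hexabenzyl ether/ester from step 14
Product: 21 monomethyl lithospermate, (2R)-3-(3,4-dihydroxyphenyl)-2-{[(2E)-3-[(2S,3S)-2-(3,4-dihydroxyphenyl)-7-hydroxy-3-(methoxycarbonyl)-2,3-dihydro-1-benzofuran-4-yl]prop-2-enoyl]oxy}propanoic acid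
Conditions: BCl3, C6HMe5, CH2Cl2, −78 to −40 °C; then H2O–THF
Reagents that add atoms: none
Why: Lewis-acid debenzylation with a non-basic cation scavenger (Friedel–Crafts transfer of benzyl to pentamethylbenzene) should cleave the five aryl benzyl ethers and the benzyl ester at low temperature while the methyl ester, the cinnamate and the alkene, which hydrogenolysis would not spare, remain.

**Compound list**

1 | 2-(benzyloxy)phenol | Oc1ccccc1OCc1ccccc1 | starting material
2 | 2-(benzyloxy)phenyl acetate | CC(=O)Oc1ccccc1OCc1ccccc1 | intermediate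
3 | 2-(benzyloxy)-5-bromophenyl acetate | CC(=O)Oc1cc(Br)ccc1OCc1ccccc1 | intermediate
4 | 2-(benzyloxy)-5-bromophenol | Oc1cc(Br)ccc1OCc1ccccc1 | intermediate (not isolated)
5 | 2-(allyloxy)-1-(benzyloxy)-4-bromobenzene | C=CCOc1cc(Br)ccc1OCc1ccccc1 | intermediate
6 | 6-allyl-2-(benzyloxy)-5-bromocyclohexa-2,4-dien-1-one (racemic) | C=CCC1C(Br)=CC=C(OCc2ccccc2)C1=O | intermediate (not isolated)
7 | 2-allyl-6-(benzyloxy)-3-bromophenol | C=CCc1c(Br)ccc(OCc2ccccc2)c1O | intermediate
8 | 3,4-bis(benzyloxy)benzyl chloride | ClCc1ccc(OCc2ccccc2)c(OCc2ccccc2)c1 | starting material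
9 | 3-allyl-1-(benzyloxy)-2-{[3,4-bis(benzyloxy)benzyl]oxy}-4-bromobenzene | C=CCc1c(Br)ccc(OCc2ccccc2)c1OCc1ccc(OCc2ccccc2)c(OCc2ccccc2)c1 | intermediate
10 | 3-[3-(benzyloxy)-2-{[3,4-bis(benzyloxy)benzyl]oxy}-6-bromophenyl]propane-1,2-diol (racemic) | OCC(O)Cc1c(Br)ccc(OCc2ccccc2)c1OCc1ccc(OCc2ccccc2)c(OCc2ccccc2)c1 | intermediate (not isolated)
11 | 2-[3-(benzyloxy)-2-{[3,4-bis(benzyloxy)benzyl]oxy}-6-bromophenyl]acetaldehyde | O=CCc1c(Br)ccc(OCc2ccccc2)c1OCc1ccc(OCc2ccccc2)c(OCc2ccccc2)c1 | intermediate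
12 | 2-[3-(benzyloxy)-2-{[3,4-bis(benzyloxy)benzyl]oxy}-6-bromophenyl]acetic acid | OC(=O)Cc1c(Br)ccc(OCc2ccccc2)c1OCc1ccc(OCc2ccccc2)c(OCc2ccccc2)c1 | intermediate
13 | methyl 2-[3-(benzyloxy)-2-{[3,4-bis(benzyloxy)benzyl]oxy}-6-bromophenyl]acetate | COC(=O)Cc1c(Br)ccc(OCc2ccccc2)c1OCc1ccc(OCc2ccccc2)c(OCc2ccccc2)c1 | intermediate
14 | methyl 2-[3-(benzyloxy)-2-{[3,4-bis(benzyloxy)benzyl]oxy}-6-bromophenyl]-2-diazoacetate | COC(=O)C(=[N+]=[N-])c1c(Br)ccc(OCc2ccccc2)c1OCc1ccc(OCc2ccccc2)c(OCc2ccccc2)c1 | intermediate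
15 | methyl (2S,3R)-7-(benzyloxy)-2-[3,4-bis(benzyloxy)phenyl]-4-bromo-2,3-dihydro-1-benzofuran-3-carboxylate (cis) | COC(=O)[C@@H]1c2c(Br)ccc(OCc3ccccc3)c2O[C@@H]1c1ccc(OCc2ccccc2)c(OCc2ccccc2)c1 | intermediate
16 | methyl (2S,3S)-7-(benzyloxy)-2-[3,4-bis(benzyloxy)phenyl]-4-bromo-2,3-dihydro-1-benzofuran-3-carboxylate (trans) | COC(=O)[C@H]1c2c(Br)ccc(OCc3ccccc3)c2O[C@@H]1c1ccc(OCc2ccccc2)c(OCc2ccccc2)c1 | intermediate
17 | (R)-danshensu, (2R)-3-(3,4-dihydroxyphenyl)-2-hydroxypropanoic acid | O=C(O)[C@H](O)Cc1ccc(O)c(O)c1 | starting material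
18 | benzyl (2R)-3-[3,4-bis(benzyloxy)phenyl]-2-hydroxypropanoate | O[C@H](Cc1ccc(OCc2ccccc2)c(OCc2ccccc2)c1)C(=O)OCc1ccccc1 | intermediate
19 | benzyl (2R)-2-(acryloyloxy)-3-[3,4-bis(benzyloxy)phenyl]propanoate | C=CC(=O)O[C@H](Cc1ccc(OCc2ccccc2)c(OCc2ccccc2)c1)C(=O)OCc1ccccc1 | intermediate
20 | hexabenzyl monomethyl lithospermate (2S,3S; E; 2R in the side chain) | COC(=O)[C@H]1c2c(/C=C/C(=O)O[C@H](Cc3ccc(OCc4ccccc4)c(OCc4ccccc4)c3)C(=O)OCc3ccccc3)ccc(OCc3ccccc3)c2O[C@@H]1c1ccc(OCc2ccccc2)c(OCc2ccccc2)c1 | intermediate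
21 | monomethyl lithospermate | COC(=O)[C@H]1c2c(/C=C/C(=O)O[C@H](Cc3ccc(O)c(O)c3)C(=O)O)ccc(O)c2O[C@@H]1c1ccc(O)c(O)c1 | target

**Step count.** 15 steps in total; the longest linear sequence is 13 steps (steps 1–11, 14 and 15 from compound 1).

**Steps most likely to fail**

Step 10. The ortho bromine forces the aryl ring out of the carbene plane, so the chiral pocket may distinguish the two enantiotopic hydrogens poorly. The hindered carbene may also dimerise or be intercepted by adventitious water before it cyclises. Fallback, from 12 back to 16: stereocontrol is moved onto a covalent auxiliary. Acid 12 is esterified (EDC, DMAP, CH2Cl2) with (2S)-2-hydroxy-1-(pyrrolidin-1-yl)propan-1-one to give (2S)-1-oxo-1-(pyrrolidin-1-yl)propan-2-yl 2-[3-(benzyloxy)-2-{[3,4-bis(benzyloxy)benzyl]oxy}-6-bromophenyl]acetate F1. Diazo transfer (p-ABSA, DBU) should give the corresponding 2-diazoacetate F2. Cyclisation with Rh2(DOSP)4 of the required handedness in CH2Cl2–hexane should then proceed under double stereodifferentiation to the auxiliary ester of the (2S)-dihydrobenzofuran F3, whose diastereomers can be separated by chromatography or crystallisation. Whether the S- or the R-lactamide is the matched partner would be settled by a test cyclisation. NaOMe in MeOH then exchanges the auxiliary for methyl and equilibrates C3 in the same operation, returning to 16.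

Step 15. The Lewis acid may ionise the C2–O1 bond, a para-oxygenated benzylic ether, leading to ring opening or scrambling at C2. The benzyl ester may also lag behind the ethers, so that the conditions needed to finish it endanger the methyl ester. Fallback, from 16 and 19 back to 21: the benzyl groups are removed from the two small fragments and replaced by silyl groups, so that the last step is a fluoride desilylation.
- Core: 16 is debenzylated (BCl3, C6HMe5, −78 °C) to methyl (2S,3S)-4-bromo-2-(3,4-dihydroxyphenyl)-7-hydroxy-2,3-dihydro-1-benzofuran-3-carboxylate F4, which is silylated (TBSCl, imidazole, DMF) to its tris(tert-butyldimethylsilyl) ether F5.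
- Side chain: 19 is debenzylated in the same way to (2R)-2-(acryloyloxy)-3-(3,4-dihydroxyphenyl)propanoic acid F6, which is silylated to tert-butyldimethylsilyl (2R)-2-(acryloyloxy)-3-[3,4-bis(tert-butyldimethylsilyloxy)phenyl]propanoate F7.
- Union and release: Heck coupling of F5 with F7 under the conditions of step 14 should give the hexasilyl derivative of the target F8, and Et3N·3HF in THF then releases 21.

Step 14. Oxidative addition at the hindered, electron-rich C4–Br may be slow, so that acrylate oligomerisation or base-induced epimerisation of the lactate centre competes. Fallback, from 16 back to 20: the C–C bond and the ester bond are made separately. Heck coupling of 16 with acrylic acid (Pd(OAc)2, P(o-tol)3, Et3N, DMF, 90 °C), a small and robust partner that tolerates forcing conditions, should give (E)-3-[(2S,3S)-7-(benzyloxy)-2-[3,4-bis(benzyloxy)phenyl]-3-(methoxycarbonyl)-2,3-dihydro-1-benzofuran-4-yl]prop-2-enoic acid F9. Steglich esterification of F9 with alcohol 18 (EDC, DMAP, CH2Cl2) then gives 20.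

**Further compounds**

F1 | step 10 | (2S)-1-oxo-1-(pyrrolidin-1-yl)propan-2-yl 2-[3-(benzyloxy)-2-{[3,4-bis(benzyloxy)benzyl]oxy}-6-bromophenyl]acetate | C[C@H](OC(=O)Cc1c(Br)ccc(OCc2ccccc2)c1OCc1ccc(OCc2ccccc2)c(OCc2ccccc2)c1)C(=O)N1CCCC1
F2 | step 10 | (2S)-1-oxo-1-(pyrrolidin-1-yl)propan-2-yl 2-[3-(benzyloxy)-2-{[3,4-bis(benzyloxy)benzyl]oxy}-6-bromophenyl]-2-diazoacetate | C[C@H](OC(=O)C(=[N+]=[N-])c1c(Br)ccc(OCc2ccccc2)c1OCc1ccc(OCc2ccccc2)c(OCc2ccccc2)c1)C(=O)N1CCCC1
F3 | step 10 | (2S)-1-oxo-1-(pyrrolidin-1-yl)propan-2-yl (2S,3S)-7-(benzyloxy)-2-[3,4-bis(benzyloxy)phenyl]-4-bromo-2,3-dihydro-1-benzofuran-3-carboxylate | C[C@H](OC(=O)[C@H]1c2c(Br)ccc(OCc3ccccc3)c2O[C@@H]1c1ccc(OCc2ccccc2)c(OCc2ccccc2)c1)C(=O)N1CCCC1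
F4 | step 15 | methyl (2S,3S)-4-bromo-2-(3,4-dihydroxyphenyl)-7-hydroxy-2,3-dihydro-1-benzofuran-3-carboxylate | COC(=O)[C@H]1c2c(Br)ccc(O)c2O[C@@H]1c1ccc(O)c(O)c1
F5 | step 15 | methyl (2S,3S)-4-bromo-7-(tert-butyldimethylsilyloxy)-2-[3,4-bis(tert-butyldimethylsilyloxy)phenyl]-2,3-dihydro-1-benzofuran-3-carboxylate | COC(=O)[C@H]1c2c(Br)ccc(O[Si](C)(C)C(C)(C)C)c2O[C@@H]1c1ccc(O[Si](C)(C)C(C)(C)C)c(O[Si](C)(C)C(C)(C)C)c1
F6 | step 15 | (2R)-2-(acryloyloxy)-3-(3,4-dihydroxyphenyl)propanoic acid | C=CC(=O)O[C@H](Cc1ccc(O)c(O)c1)C(=O)O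
F7 | step 15 | tert-butyldimethylsilyl (2R)-2-(acryloyloxy)-3-[3,4-bis(tert-butyldimethylsilyloxy)phenyl]propanoate | C=CC(=O)O[C@H](Cc1ccc(O[Si](C)(C)C(C)(C)C)c(O[Si](C)(C)C(C)(C)C)c1)C(=O)O[Si](C)(C)C(C)(C)C
F8 | step 15 | hexakis(tert-butyldimethylsilyl) derivative of monomethyl lithospermate (five aryl silyl ethers, one silyl ester) | COC(=O)[C@H]1c2c(/C=C/C(=O)O[C@H](Cc3ccc(O[Si](C)(C)C(C)(C)C)c(O[Si](C)(C)C(C)(C)C)c3)C(=O)O[Si](C)(C)C(C)(C)C)ccc(O[Si](C)(C)C(C)(C)C)c2O[C@@H]1c1ccc(O[Si](C)(C)C(C)(C)C)c(O[Si](C)(C)C(C)(C)C)c1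
F9 | step 14 | (E)-3-[(2S,3S)-7-(benzyloxy)-2-[3,4-bis(benzyloxy)phenyl]-3-(methoxycarbonyl)-2,3-dihydro-1-benzofuran-4-yl]prop-2-enoic acid | COC(=O)[C@H]1c2c(/C=C/C(=O)O)ccc(OCc3ccccc3)c2O[C@@H]1c1ccc(OCc2ccccc2)c(OCc2ccccc2)c1
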